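**Retrosynthetic overview**

- Ring A is the benzo ring, ring B the 4-methoxyphenyl ring, ring C the pyranone. The strategy rests on C4: it is an aryl ketone carbon of ring A ortho to the ether oxygen O1. Ring C is therefore cut at C3–C4, and C4 becomes the CHO of a salicylaldehyde whose O-propargyl ether already holds C2, C3, the benzylic C9 and ring B.
- C3–C4 is formed by carbene-catalysed hydroacylation of the tethered aryl alkyne (acyl-anion umpolung of the aldehyde), which gives the (E)-3-benzylidenechromanone. Shift of C3=C9 into the ring, desilylation and Duff formylation at C8 (C6 is blocked by methyl) finish the target.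
- The alkynyl aldehyde comes from Mitsunobu etherification of a 6-hydroxybenzaldehyde. Its CHO is placed by ortho-lithiation between OMOM and OMe, and the 1,3,5-oxygen pattern by iridium-catalysed C–H borylation/oxidation of the silyl ether of 3-methoxy-2-methylphenol, so that 5-OMe and the 7-oxygen differ from the first step.
- Ring order: rings A and B are bought; ring C is the only ring made (step 7).

Key step: step 7

Assumption: 3-methoxy-2-methylphenol and 3-(4-methoxyphenyl)prop-2-yn-1-ol are taken as purchasable; the target has no stereocentre, and the only stereochemical element on the way is the E double bond set in the key step.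

**Route**

Step 1
Reactants: 1 3-methoxy-2-methylphenol
Product: 2 (3-methoxy-2-methylphenoxy)triisopropylsilane
Conditions: TIPSCl, imidazole, DMF, rt to 40 °C
Reagents that add atoms: triisopropylsilyl chloride, CC(C)[Si](Cl)(C(C)C)C(C)C
Why: Imidazole-promoted O-silylation of a phenol is routine, and the bulky, non-coordinating silyl ether marks this oxygen as the future 7-OH and later keeps metalation away from its side of the ring.

Step 2
Reactants: 2 (3-methoxy-2-methylphenoxy)triisopropylsilane
Product: 4 3-methoxy-4-methyl-5-(triisopropylsilyloxy)phenol, via aryl pinacol boronate 3 (not isolated)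
Conditions: [Ir(OMe)(cod)]2 (1.5 mol %), 4,4'-di-tert-butyl-2,2'-bipyridine (3 mol %), B2pin2 (1.0 equiv), THF, 80 °C; then Oxone (2KHSO5·KHSO4·K2SO4), acetone/H2O, rt, NaHSO3 quench
Reagents that add atoms: bis(pinacolato)diboron, CC1(C)OB(OC1(C)C)B1OC(C)(C)C(C)(C)O1 (boron of intermediate 3); potassium peroxymonosulfate, [K+].[O-]S(=O)(=O)OO (phenol oxygen)
Why: Sterically governed iridium-catalysed C–H borylation should take the only ring C–H without an ortho substituent (para to the methyl group), and peroxymonosulfate oxidation of the C–B bond puts the hydroxyl on the same carbon.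

Step 3
Reactants: 4 3-methoxy-4-methyl-5-(triisopropylsilyloxy)phenol
Product: 5 [3-methoxy-5-(methoxymethoxy)-2-methylphenoxy]triisopropylsilane
Conditions: MOMCl, iPr2NEt, CH2Cl2, 0 °C to rt
Reagents that add atoms: chloromethyl methyl ether, COCCl
Why: O-alkylation of the phenol with the reactive α-chloro ether gives the methoxymethyl ether, which protects this oxygen and is a strong director for ortho-metalation.

Step 4
Reactants: 5 [3-methoxy-5-(methoxymethoxy)-2-methylphenoxy]triisopropylsilane
Product: 7 2-methoxy-6-(methoxymethoxy)-3-methyl-4-(triisopropylsilyloxy)benzaldehyde, via aryllithium 6 (not isolated)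
Conditions: n-BuLi, TMEDA, THF, 0 °C; DMF, 0 °C to rt; aq. NH4Cl
Reagents that add atoms: n-butyllithium, [Li]CCCC (lithium of intermediate 6); N,N-dimethylformamide, CN(C)C=O
Why: Directed ortho-metalation should occur at the C–H flanked by the two coordinating ethers (OMOM and OMe) and not at the C–H next to the bulky silyl ether, and DMF formylates the aryllithium.

Step 5
Reactants: 7 2-methoxy-6-(methoxymethoxy)-3-methyl-4-(triisopropylsilyloxy)benzaldehyde
Product: 8 6-hydroxy-2-methoxy-3-methyl-4-(triisopropylsilyloxy)benzaldehyde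
Conditions: 3 M aq. HCl, THF, rt to 40 °C
Reagents that add atoms: none
Why: Acid hydrolysis of the formaldehyde acetal is fast for an aryl MOM ether ortho to a carbonyl group, while an aryl triisopropylsilyl ether resists dilute aqueous acid.

Step 6
Reactants: 8 6-hydroxy-2-methoxy-3-methyl-4-(triisopropylsilyloxy)benzaldehyde; 9 3-(4-methoxyphenyl)prop-2-yn-1-ol
Product: 10 2-methoxy-6-{[3-(4-methoxyphenyl)prop-2-yn-1-yl]oxy}-3-methyl-4-(triisopropylsilyloxy)benzaldehyde
Conditions: PPh3, DIAD, THF, 0 °C to rt
Reagents that add atoms: none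
Why: Mitsunobu etherification joins the acidic salicylaldehyde hydroxyl to the unhindered primary propargylic alcohol under neutral conditions, which spare the silyl ether and the aldehyde and cannot isomerise the propargyl ether to an allene.

Step 7
Reactants: 10 2-methoxy-6-{[3-(4-methoxyphenyl)prop-2-yn-1-yl]oxy}-3-methyl-4-(triisopropylsilyloxy)benzaldehyde
Product: 12 (E)-5-methoxy-3-(4-methoxybenzylidene)-6-methyl-7-(triisopropylsilyloxy)chroman-4-one, via Breslow intermediate 11 (not isolated)
Conditions: 3-benzyl-5-(2-hydroxyethyl)-4-methylthiazolium chloride (20 mol %), K2CO3 (40 mol %), THF, 70 °C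
Reagents that add atoms: none
Why: The thiazol-2-ylidene set free by K2CO3 adds to the aldehyde and proton transfer gives Breslow intermediate 11, whose nucleophilic C4 attacks alkyne carbon C3 while its hydroxyl proton passes to C9 in a concerted Conia-ene-like transition state; collapse of the alkoxide then expels the carbene and leaves the enone. The closest known reaction is the N-heterocyclic-carbene-catalysed intramolecular hydroacylation of unactivated alkynes in O-propargyl salicylaldehydes, which gives 3-alkylidenechroman-4-ones. Ring C closes 6-exo-dig through the new C3–C4 bond, its size fixed by the O1–C2 tether. No stereocentre is formed; syn delivery of the acyl carbon and the proton across the alkyne sets the E geometry (anisyl trans to C4=O). The step needs cyclisation to win over benzoin dimerisation and over base-induced propargyl-to-allenyl isomerisation: the two ortho ethers flanking the CHO hinder attack of the acyl-anion equivalent on a second aldehyde, and the weak carbonate base leaves the propargylic CH2 alone.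

Step 8
Reactants: 12 (E)-5-methoxy-3-(4-methoxybenzylidene)-6-methyl-7-(triisopropylsilyloxy)chroman-4-one
Product: 13 5-methoxy-3-(4-methoxybenzyl)-6-methyl-7-(triisopropylsilyloxy)-4H-chromen-4-one
Conditions: RhCl3·3H2O (10 mol %), EtOH, 80 °C
Reagents that add atoms: none
Why: Rhodium-hydride addition/β-hydride elimination moves the exocyclic C3=C9 bond to C2=C3, driven by formation of the aromatic 4-pyranone; this is a known isomerisation of (E)-3-benzylidenechroman-4-ones to 3-benzylchromones.

Step 9
Reactants: 13 5-methoxy-3-(4-methoxybenzyl)-6-methyl-7-(triisopropylsilyloxy)-4H-chromen-4-one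
Product: 14 7-hydroxy-5-methoxy-3-(4-methoxybenzyl)-6-methyl-4H-chromen-4-one
Conditions: Bu4NF, AcOH, THF, 0 °C to rt
Reagents that add atoms: none
Why: Fluoride cleaves the aryl silyl ether through the strong Si–F bond, and the acetic acid buffer keeps the medium from opening the chromone at C2.

Step 10
Reactants: 14 7-hydroxy-5-methoxy-3-(4-methoxybenzyl)-6-methyl-4H-chromen-4-one
Product: 16 7-hydroxy-5-methoxy-3-(4-methoxybenzyl)-6-methyl-4-oxo-4H-chromene-8-carbaldehyde, via 8-aldimine 15 (not isolated)
Conditions: hexamethylenetetramine, AcOH, 100 °C; then 3 M aq. HCl, 80 °C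
Reagents that add atoms: hexamethylenetetramine, C1N2CN3CN1CN(C2)C3 (formyl carbon); water, O (formyl oxygen)
Why: In the Duff reaction the iminium ion from protonated hexamethylenetetramine attacks the phenol ortho position, here C8 (the only free carbon of ring A, activated by 7-OH, O1 and 5-OMe), and redox transfer followed by acid hydrolysis of the aldimine gives the aldehyde, while ring B, which has no free phenol, should not react in acetic acid.

**Compound list**

1 | 3-methoxy-2-methylphenol | COc1cccc(O)c1C | starting material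
2 | (3-methoxy-2-methylphenoxy)triisopropylsilane | COc1cccc(O[Si](C(C)C)(C(C)C)C(C)C)c1C | intermediate
3 | 2-[3-methoxy-4-methyl-5-(triisopropylsilyloxy)phenyl]-4,4,5,5-tetramethyl-1,3,2-dioxaborolane | COc1cc(B2OC(C)(C)C(C)(C)O2)cc(O[Si](C(C)C)(C(C)C)C(C)C)c1C | intermediate (not isolated)
4 | 3-methoxy-4-methyl-5-(triisopropylsilyloxy)phenol | COc1cc(O)cc(O[Si](C(C)C)(C(C)C)C(C)C)c1C | intermediate
5 | [3-methoxy-5-(methoxymethoxy)-2-methylphenoxy]triisopropylsilane | COCOc1cc(OC)c(C)c(O[Si](C(C)C)(C(C)C)C(C)C)c1 | intermediate
6 | [2-methoxy-6-(methoxymethoxy)-3-methyl-4-(triisopropylsilyloxy)phenyl]lithium | [Li]c1c(OCOC)cc(O[Si](C(C)C)(C(C)C)C(C)C)c(C)c1OC | intermediate (not isolated)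
7 | 2-methoxy-6-(methoxymethoxy)-3-methyl-4-(triisopropylsilyloxy)benzaldehyde | O=Cc1c(OCOC)cc(O[Si](C(C)C)(C(C)C)C(C)C)c(C)c1OC | intermediate
8 | 6-hydroxy-2-methoxy-3-methyl-4-(triisopropylsilyloxy)benzaldehyde | O=Cc1c(O)cc(O[Si](C(C)C)(C(C)C)C(C)C)c(C)c1OC | intermediate
9 | 3-(4-methoxyphenyl)prop-2-yn-1-ol | COc1ccc(C#CCO)cc1 | starting material
10 | 2-methoxy-6-{[3-(4-methoxyphenyl)prop-2-yn-1-yl]oxy}-3-methyl-4-(triisopropylsilyloxy)benzaldehyde | O=Cc1c(OCC#Cc2ccc(OC)cc2)cc(O[Si](C(C)C)(C(C)C)C(C)C)c(C)c1OC | intermediate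
11 | Breslow intermediate: 2-{hydroxy[aryl]methylidene}-3-benzyl-5-(2-hydroxyethyl)-4-methyl-2,3-dihydrothiazole, aryl being the ring of 10 | OC(=C1SC(CCO)=C(C)N1Cc1ccccc1)c1c(OCC#Cc2ccc(OC)cc2)cc(O[Si](C(C)C)(C(C)C)C(C)C)c(C)c1OC | intermediate (not isolated)
12 | (E)-5-methoxy-3-(4-methoxybenzylidene)-6-methyl-7-(triisopropylsilyloxy)chroman-4-one | COc1ccc(/C=C2/C(=O)c3c(OC)c(C)c(O[Si](C(C)C)(C(C)C)C(C)C)cc3OC2)cc1 | intermediate
13 | 5-methoxy-3-(4-methoxybenzyl)-6-methyl-7-(triisopropylsilyloxy)-4H-chromen-4-one | COc1ccc(Cc2coc3cc(O[Si](C(C)C)(C(C)C)C(C)C)c(C)c(OC)c3c2=O)cc1 | intermediate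
14 | 7-hydroxy-5-methoxy-3-(4-methoxybenzyl)-6-methyl-4H-chromen-4-one | COc1ccc(Cc2coc3cc(O)c(C)c(OC)c3c2=O)cc1 | intermediate
15 | 7-hydroxy-8-(iminomethyl)-5-methoxy-3-(4-methoxybenzyl)-6-methyl-4H-chromen-4-one | COc1ccc(Cc2coc3c(C=N)c(O)c(C)c(OC)c3c2=O)cc1 | intermediate (not isolated)
16 | 7-hydroxy-5-methoxy-3-(4-methoxybenzyl)-6-methyl-4-oxo-4H-chromene-8-carbaldehyde (CNP0177360.0) | COc1ccc(Cc2coc3c(C=O)c(O)c(C)c(OC)c3c2=O)cc1 | target

**Step count**

Total steps: 10. Longest linear sequence: 10 steps (1 to 16); alkyne 9 is bought.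

**Steps most likely to fail**

1. Step 7. The carbene may add only slowly to the electron-rich, doubly ortho-substituted aldehyde, so that carbonate-induced isomerisation of the propargyl ether or loss of the silyl ether overtakes cyclisation. The fallback sets out from 8 and comes back at 13; it closes ring C at O1–C2 by the classical homoisoflavone route. 1-(2-Bromoethyl)-4-methoxybenzene and magnesium in THF should give 2-(4-methoxyphenyl)ethylmagnesium bromide F1. Addition of 2.5 equiv of it to 8 (THF, 0 °C; the first equivalent is used up by the phenol) should give racemic 1-[6-hydroxy-2-methoxy-3-methyl-4-(triisopropylsilyloxy)phenyl]-3-(4-methoxyphenyl)propan-1-ol F2. Oxidation with MnO2 (CH2Cl2, rt) should give the dihydrochalcone 1-[6-hydroxy-2-methoxy-3-methyl-4-(triisopropylsilyloxy)phenyl]-3-(4-methoxyphenyl)propan-1-one F3. Heating F3 with N,N-dimethylformamide dimethyl acetal (toluene, 100 °C) should form the enaminone at the α-methylene and close the pyranone with loss of dimethylamine, giving 13, from which steps 9 and 10 follow.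

2. Step 10. Aminomethylation of the weakly nucleophilic, vinylogous-acid phenol may be sluggish, the redox step to the aldimine may stall, or ring B may react under more forcing acid. The fallback sets out from 14 and comes back at 16. NIS (MeCN, 0 °C) should iodinate the only free position of ring A to give 7-hydroxy-8-iodo-5-methoxy-3-(4-methoxybenzyl)-6-methyl-4H-chromen-4-one F4. Suzuki–Miyaura coupling with potassium vinyltrifluoroborate (PdCl2(dppf), Et3N, n-PrOH, 80 °C) should give 8-ethenyl-7-hydroxy-5-methoxy-3-(4-methoxybenzyl)-6-methyl-4H-chromen-4-one F5. Lemieux–Johnson cleavage of the styrene-type double bond (OsO4 cat., NaIO4, 2,6-lutidine, dioxane/H2O) should then give 16; the electron-poor C2=C3 bond of the chromone should react far more slowly.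

3. Step 5. The acid needed to hydrolyse the acetal may also remove part of the aryl silyl ether, giving a mixture of mono- and diphenols. The fallback sets out from 7 and comes back at 8; it gives up selectivity in the deprotection and relies on selective silylation instead. Bu4NF (THF, 0 °C) followed by 3 M aq. HCl (THF, 50 °C) should remove both groups to give 4,6-dihydroxy-2-methoxy-3-methylbenzaldehyde F6. TIPSCl (1.05 equiv) and imidazole in DMF at 0 °C should then silylate only the 4-hydroxyl, because the 6-hydroxyl is held in a hydrogen bond to the aldehyde, giving 8.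

**Further compounds**

F1 | step 7 | 2-(4-methoxyphenyl)ethylmagnesium bromide | COc1ccc(CC[Mg]Br)cc1
F2 | step 7 | 1-[6-hydroxy-2-methoxy-3-methyl-4-(triisopropylsilyloxy)phenyl]-3-(4-methoxyphenyl)propan-1-ol (racemic) | COc1ccc(CCC(O)c2c(O)cc(O[Si](C(C)C)(C(C)C)C(C)C)c(C)c2OC)cc1
F3 | step 7 | 1-[6-hydroxy-2-methoxy-3-methyl-4-(triisopropylsilyloxy)phenyl]-3-(4-methoxyphenyl)propan-1-one | COc1ccc(CCC(=O)c2c(O)cc(O[Si](C(C)C)(C(C)C)C(C)C)c(C)c2OC)cc1
F4 | step 10 | 7-hydroxy-8-iodo-5-methoxy-3-(4-methoxybenzyl)-6-methyl-4H-chromen-4-one | COc1ccc(Cc2coc3c(I)c(O)c(C)c(OC)c3c2=O)cc1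
F5 | step 10 | 8-ethenyl-7-hydroxy-5-methoxy-3-(4-methoxybenzyl)-6-methyl-4H-chromen-4-one | COc1ccc(Cc2coc3c(C=C)c(O)c(C)c(OC)c3c2=O)cc1
F6 | step 5 | 4,6-dihydroxy-2-methoxy-3-methylbenzaldehyde | O=Cc1c(O)cc(O)c(C)c1OC
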